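The readings come from a simulation with made-up constants, and the scatter is random.

Hours are the unit I reckon in: I follow one molecule of J in the flask, which must first become L and then escape turning into D until the reading.

all flasks: J 0.11 M; X 9.2 mM (held); Q 2 mol%

| charge | remark | time |
|---|---|---|
| winter | the very flask that is asked about, followed so far |  |
| flask |  | 3.0 d |

- winter (time / h: L / %, J / %): 2.00: 8.8, 89.8; 4.00: 19.3, 80.5; 6.00: 28.4, 73.1; 8.00: 36.7, 61.9; 10.0: 46.5, 52.4; 12.0: 54.2, 43.9

(scatter of a reading: 1 percentage point)

- the L standing at 3.0 d, as a percentage of the J charged
- concentration of E in solution at 3.0 d, in percent of saturation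

- at the start none of E is dissolved
- steps thought possible: X <-> E; J + E + Q -> Q + L; L -> D

Its chances hang on two quantities, and I ask first what an error in each costs. One is when the molecule becomes L. In the winter run, which is this flask, L gains about the same each hour while J falls from 89.8% to 43.9%, which reads as the dissolving of X being the rate-limiting step. Taking that pace to the end of J, half the run-out time is the mean birth time of L, 11.1 h. The reading before gives 10.8 h, a shift I price below.

The other is the loss constant of L, and it matters. The last reading leaves a deficit of 1.9 percentage points on a scatter of 1 point. Set against the L-hours so far, it reads as 0.00584 /h. Survival is then 70.0%, my figure; the shift in birth time moves it by 0.13 points, but a doubled constant gives 49.1%. The winter pace supplies the saturation concentration of E in 1.85 h, a time scale shorter than the 49.9 h between my reckoned end of J and the reading, so I expect saturation.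

The forecast, reckoning that “L has aged about 61 h on average”, says 75%, between 60% and 92%, and 100% of saturation, between 95% and 100%.

The flask gives 69.3% and 100%.

    X ⇌ E, rate k1*(csat - [E]) (kL = 0.00960 /min)
    J + E + Q → Q + L (k = 3900 /M²/min)
    L → D (k = 1.00 × 10⁻⁴ /min)

The forecast stands 5.7 points above the flask. With the constant of the last step, 1.0 × 10⁻⁴ /min, the same birth time gives the flask a survival of 69.4%. The neighbouring flask has the same charges but is read at 5.0 d; its age is 109 h, so the reckoning gives 52.0%, and that neighbouring flask holds L at 51.9%.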